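**Retrosynthetic overview**

1. The target is a monocyclic bisabolane triester. Its cyclohexane atoms are called here C1 (O-angelate), C2 (CH2), C3 (C-methyl), C4 (O-acetate), C5 (CH2) and C6 (side chain).
2. Last disconnections: the C1–O angelate, then the C4 acetate and C4 carbinol (from a ketone), then the C2–C3 single bond (from an enone C=C).
3. Key disconnection: bonds C6–C1 and C2–C3 of a 4-silyloxycyclohex-2-enone. The precursors are an acyclic ethyl enone (C3–C4–C5–C6 plus the whole acetoxylated side chain) and silyloxyacetaldehyde (C1 and C2). One amine-catalysed Michael/aldol-condensation annulation makes the only carbocycle, sets C1 and C6, and puts both ring oxygens in place.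
4. Enabling feature: the 1,4-related oxygens on C1 and C4 with the methyl on C3. C4 as a ketone makes C6 an enone β-carbon and C3 an enolisable α′-carbon; the C1 oxygen makes C1 the α-carbon of an α-oxy aldehyde whose carbonyl carbon ends as the ring CH2 (C2).
5. The enone comes by olefination from a cis-α-methyl-γ-lactone (a temporary ring, opened as a Weinreb amide). Its two stereocentres come from a chiral-pool bromo ester and an oxazaborolidine-catalysed ketone reduction. Ring order: lactone (temporary), then the cyclohexane.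

Key step: step 6

Assumption: the enamine of the silyloxy aldehyde reacts as its (E)-isomer, and the oxazaborolidine catalyst reads the 2-methylprop-1-enyl group as the large ketone substituent, as is usual for enones.

**Step 1**
Reactants: 1 methyl (S)-3-bromo-2-methylpropanoate; 2 3-methylbut-2-enoyl chloride
Product: 4 methyl (R)-2,6-dimethyl-4-oxohept-5-enoate, via organozinc bromide 3 (not isolated)
Conditions: Zn dust, LiCl, THF, 40 °C; then Pd(PPh3)4 (5 mol %), 2, 0 °C → rt
Reagents that add atoms: none
Why: Zinc insertion into the primary bromide gives a configurationally stable β-zincio ester, and Negishi acylation by the enoyl chloride should give the γ-keto ester with the stereocentre taken unchanged from 1 (the descriptor changes only through the priority switch).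

**Step 2**
Reactants: 4 methyl (R)-2,6-dimethyl-4-oxohept-5-enoate
Product: 6 (3R,5R)-3-methyl-5-(2-methylprop-1-en-1-yl)oxolan-2-one, via hydroxy ester 5 (not isolated)
Conditions: (S)-2-methyl-CBS-oxazaborolidine (10 mol %), catecholborane, toluene, −78 °C; MeOH quench; then p-TsOH·H2O (cat.), CH2Cl2, rt
Reagents that add atoms: none
Why: Corey–Bakshi–Shibata reduction of the enone carbonyl, with the alkenyl group as the large substituent, should give the (R)-allylic alcohol under catalyst control, and acid-catalysed lactonisation (5-exo-trig) then closes the cis-lactone.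

**Step 3**
Reactants: 6 (3R,5R)-3-methyl-5-(2-methylprop-1-en-1-yl)oxolan-2-one
Product: 8 (4R,6R)-7-[methoxy(methyl)amino]-2,6-dimethyl-7-oxohept-2-en-4-yl acetate, via hydroxy Weinreb amide 7 (not isolated)
Conditions: MeNH(OMe), Me3Al, CH2Cl2, 0 °C → rt; aq. potassium sodium tartrate work-up; crude at once Ac2O, DMAP (cat.), pyridine, 0 °C
Reagents that add atoms: N,O-dimethylhydroxylamine CNOC; acetic anhydride CC(=O)OC(C)=O
Why: Weinreb aminolysis of the lactone by the aluminium amide opens the ring, and immediate acetylation of the freed allylic alcohol blocks relactonisation and installs the side-chain acetate of the target; no stereocentre is touched.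

**Step 4**
Reactants: 8 (4R,6R)-7-[methoxy(methyl)amino]-2,6-dimethyl-7-oxohept-2-en-4-yl acetate
Product: 9 (4R,6R)-2,6-dimethyl-7-oxohept-2-en-4-yl acetate
Conditions: Cp2Zr(H)Cl (Schwartz reagent, 1.5 equiv), THF, rt, 20 min
Reagents that add atoms: none
Why: Schwartz-reagent reduction of a tertiary amide stops at the aldehyde through a zirconated hemiaminal and is known to spare esters, so the acetate and the α-methyl stereocentre should survive.

**Step 5**
Reactants: 9 (4R,6R)-2,6-dimethyl-7-oxohept-2-en-4-yl acetate; 10 diethyl (2-oxobutyl)phosphonate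
Product: 11 (4R,6R,7E)-2,6-dimethyl-9-oxoundeca-2,7-dien-4-yl acetate
Conditions: LiCl, i-Pr2NEt, MeCN, rt
Reagents that add atoms: none
Why: Horner–Wadsworth–Emmons olefination under Masamune–Roush conditions is mild enough for an epimerisable α-branched aldehyde and an acetate and should give the (E)-enone.

**Step 6**
Reactants: 11 (4R,6R,7E)-2,6-dimethyl-9-oxoundeca-2,7-dien-4-yl acetate; 12 (tert-butyldimethylsilyloxy)acetaldehyde
Product: 15 (4R,6R)-6-[(1S,2S)-2-(tert-butyldimethylsilyloxy)-4-methyl-5-oxocyclohex-3-en-1-yl]-2-methylhept-2-en-4-yl acetate, via keto aldehyde Michael adduct 13 (not isolated), via aldol 14 (not isolated)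
Conditions: N-(4-dodecylphenylsulfonyl)-L-prolinamide (20 mol %), 12 (3 equiv, added over 24 h), ClCH2CH2Cl (1 M in 11), 23 °C, 72 h; then piperidinium acetate (20 mol %), 40 °C
Reagents that add atoms: none
Why: The catalyst condenses with 12 to an (E)-enamine whose α-carbon (ring C1, carrying the silyloxy group) adds to the enone β-carbon of 11 (ring C6) while the sulfonamide N–H hydrogen-bonds the enone carbonyl; hydrolysis gives keto aldehyde 13, whose ethyl-ketone α′-carbon (ring C3) then adds to the aldehyde carbon (ring C2) and the aldol 14 loses water to the conjugated enone. The closest known reaction type is the amine-catalysed Michael/aldol-condensation annulation of aldehydes with β-substituted acyclic enones (Stork–Robinson annulation in its Yamada–Otani, proline-sulfonamide form). The only ring closes by a 6-(enolendo)-exo-trig aldol addition followed by dehydration; the other aldol modes would give four-membered rings and are not available. C1 is set by the catalyst, which delivers the enone to the enamine face syn to the L-prolinamide side arm, and C6 is set relative to C1 by the synclinal enamine Michael transition state, which should give the syn adduct and hence the trans relationship of silyloxy group and side chain, also the thermodynamically preferred one in 15. The step needs cross-Michael chemoselectivity over self-aldol of 12 (secured by slow addition of excess 12 to the concentrated enone and by hydrogen-bond activation of the enone) and facial selectivity at C6 against the weak 1,2-bias of the neighbouring methyl-bearing stereocentre (secured by catalyst control, since the (E)-enone has no strong allylic-strain preference).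

**Step 7**
Reactants: 15 (4R,6R)-6-[(1S,2S)-2-(tert-butyldimethylsilyloxy)-4-methyl-5-oxocyclohex-3-en-1-yl]-2-methylhept-2-en-4-yl acetate
Product: 16 (4R,6R)-6-[(1S,2R,4S)-2-(tert-butyldimethylsilyloxy)-4-methyl-5-oxocyclohexyl]-2-methylhept-2-en-4-yl acetate
Conditions: [(Ph3P)CuH]6 (Stryker reagent, 0.25 equiv), degassed benzene, H2O (5 equiv), rt; then DBU (cat.), CH2Cl2, rt
Reagents that add atoms: none
Why: Copper hydride conjugate reduction is chemoselective for the enone over the isolated trisubstituted alkene and the allylic acetate, and protonation followed by base equilibration of the α-methyl centre should settle in the all-equatorial ketone (methyl trans to the side chain).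

**Step 8**
Reactants: 16 (4R,6R)-6-[(1S,2R,4S)-2-(tert-butyldimethylsilyloxy)-4-methyl-5-oxocyclohexyl]-2-methylhept-2-en-4-yl acetate
Product: 17 (4R,6R)-6-[(1S,2R,4S,5R)-2-(tert-butyldimethylsilyloxy)-5-hydroxy-4-methylcyclohexyl]-2-methylhept-2-en-4-yl acetate
Conditions: LiBH(s-Bu)3 (L-Selectride, 1.2 equiv), THF, −78 °C; then H2O2, pH 7 buffer, 0 °C
Reagents that add atoms: none
Why: The bulky trialkylborohydride attacks the conformationally fixed cyclohexanone along the equatorial trajectory and should give the axial alcohol cis to the neighbouring equatorial methyl group, while the acetate is not reduced at −78 °C.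

**Step 9**
Reactants: 17 (4R,6R)-6-[(1S,2R,4S,5R)-2-(tert-butyldimethylsilyloxy)-5-hydroxy-4-methylcyclohexyl]-2-methylhept-2-en-4-yl acetate
Product: 18 (4R,6R)-6-[(1S,2R,4S,5R)-5-acetoxy-2-(tert-butyldimethylsilyloxy)-4-methylcyclohexyl]-2-methylhept-2-en-4-yl acetate
Conditions: Ac2O, DMAP (cat.), pyridine, CH2Cl2, rt
Reagents that add atoms: acetic anhydride CC(=O)OC(C)=O
Why: DMAP-catalysed acyl transfer acetylates the axial secondary alcohol with retention at carbon.

**Step 10**
Reactants: 18 (4R,6R)-6-[(1S,2R,4S,5R)-5-acetoxy-2-(tert-butyldimethylsilyloxy)-4-methylcyclohexyl]-2-methylhept-2-en-4-yl acetate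
Product: 19 (4R,6R)-6-[(1S,2R,4S,5R)-5-acetoxy-2-hydroxy-4-methylcyclohexyl]-2-methylhept-2-en-4-yl acetate
Conditions: HF·pyridine, pyridine, THF, 0 °C → rt
Reagents that add atoms: none
Why: Buffered fluoride desilylation should free the ring alcohol without acyl migration (the nearest acetate is 1,4 across the ring) and without ionising the allylic acetate.

**Step 11**
Reactants: 19 (4R,6R)-6-[(1S,2R,4S,5R)-5-acetoxy-2-hydroxy-4-methylcyclohexyl]-2-methylhept-2-en-4-yl acetate
Product: 20 (1R,2S,4R,5S)-4-acetoxy-2-[(2R,4R)-4-acetoxy-6-methylhept-5-en-2-yl]-5-methylcyclohexyl (2Z)-2-methylbut-2-enoate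
Conditions: angelic acid, 2,4,6-trichlorobenzoyl chloride, Et3N, toluene, rt, 2 h; then 19, 80 °C (no DMAP)
Reagents that add atoms: angelic acid C/C=C(/C)C(=O)O
Why: Yamaguchi-type acylation through the mixed anhydride made in the flask, run without a nucleophilic catalyst, is the established way to make angelates of hindered secondary alcohols without Z → E isomerisation to the tiglate, and the carbinol centre is not touched.

**Compound list**

1 | methyl (S)-3-bromo-2-methylpropanoate | COC(=O)[C@H](C)CBr | starting material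
2 | 3-methylbut-2-enoyl chloride | CC(C)=CC(Cl)=O | starting material
3 | [(2S)-3-methoxy-2-methyl-3-oxopropyl]zinc bromide | COC(=O)[C@H](C)C[Zn]Br | intermediate
4 | methyl (R)-2,6-dimethyl-4-oxohept-5-enoate | COC(=O)[C@H](C)CC(=O)C=C(C)C | intermediate
5 | methyl (2R,4R)-4-hydroxy-2,6-dimethylhept-5-enoate | COC(=O)[C@H](C)C[C@@H](O)C=C(C)C | intermediate
6 | (3R,5R)-3-methyl-5-(2-methylprop-1-en-1-yl)oxolan-2-one | C[C@@H]1C[C@H](C=C(C)C)OC1=O | intermediate
7 | (2R,4R)-4-hydroxy-N-methoxy-N,2,6-trimethylhept-5-enamide | CON(C)C(=O)[C@H](C)C[C@@H](O)C=C(C)C | intermediate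
8 | (4R,6R)-7-[methoxy(methyl)amino]-2,6-dimethyl-7-oxohept-2-en-4-yl acetate | CON(C)C(=O)[C@H](C)C[C@H](C=C(C)C)OC(C)=O | intermediate
9 | (4R,6R)-2,6-dimethyl-7-oxohept-2-en-4-yl acetate | O=C[C@H](C)C[C@H](C=C(C)C)OC(C)=O | intermediate
10 | diethyl (2-oxobutyl)phosphonate | CCOP(=O)(CC(=O)CC)OCC | starting material
11 | (4R,6R,7E)-2,6-dimethyl-9-oxoundeca-2,7-dien-4-yl acetate | CCC(=O)/C=C/[C@H](C)C[C@H](C=C(C)C)OC(C)=O | intermediate
12 | (tert-butyldimethylsilyloxy)acetaldehyde | CC(C)(C)[Si](C)(C)OCC=O | starting material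
13 | (4R,6R,7S)-7-[(1S)-1-(tert-butyldimethylsilyloxy)-2-oxoethyl]-2,6-dimethyl-9-oxoundec-2-en-4-yl acetate | CC(C)(C)[Si](C)(C)O[C@H](C=O)[C@@H](CC(=O)CC)[C@H](C)C[C@H](C=C(C)C)OC(C)=O | intermediate
14 | (4R,6R)-6-[(1S,2S)-2-(tert-butyldimethylsilyloxy)-3-hydroxy-4-methyl-5-oxocyclohexyl]-2-methylhept-2-en-4-yl acetate (epimers at ring C3 and C4) | CC(C)(C)[Si](C)(C)O[C@@H]1C(O)C(C)C(=O)C[C@H]1[C@H](C)C[C@H](C=C(C)C)OC(C)=O | intermediate
15 | (4R,6R)-6-[(1S,2S)-2-(tert-butyldimethylsilyloxy)-4-methyl-5-oxocyclohex-3-en-1-yl]-2-methylhept-2-en-4-yl acetate | CC(C)(C)[Si](C)(C)O[C@@H]1C=C(C)C(=O)C[C@H]1[C@H](C)C[C@H](C=C(C)C)OC(C)=O | intermediate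
16 | (4R,6R)-6-[(1S,2R,4S)-2-(tert-butyldimethylsilyloxy)-4-methyl-5-oxocyclohexyl]-2-methylhept-2-en-4-yl acetate | CC(C)(C)[Si](C)(C)O[C@@H]1C[C@H](C)C(=O)C[C@H]1[C@H](C)C[C@H](C=C(C)C)OC(C)=O | intermediate
17 | (4R,6R)-6-[(1S,2R,4S,5R)-2-(tert-butyldimethylsilyloxy)-5-hydroxy-4-methylcyclohexyl]-2-methylhept-2-en-4-yl acetate | CC(C)(C)[Si](C)(C)O[C@@H]1C[C@H](C)[C@H](O)C[C@H]1[C@H](C)C[C@H](C=C(C)C)OC(C)=O | intermediate
18 | (4R,6R)-6-[(1S,2R,4S,5R)-5-acetoxy-2-(tert-butyldimethylsilyloxy)-4-methylcyclohexyl]-2-methylhept-2-en-4-yl acetate | CC(C)(C)[Si](C)(C)O[C@@H]1C[C@H](C)[C@H](OC(C)=O)C[C@H]1[C@H](C)C[C@H](C=C(C)C)OC(C)=O | intermediate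
19 | (4R,6R)-6-[(1S,2R,4S,5R)-5-acetoxy-2-hydroxy-4-methylcyclohexyl]-2-methylhept-2-en-4-yl acetate | O[C@@H]1C[C@H](C)[C@H](OC(C)=O)C[C@H]1[C@H](C)C[C@H](C=C(C)C)OC(C)=O | intermediate
20 | (1R,2S,4R,5S)-4-acetoxy-2-[(2R,4R)-4-acetoxy-6-methylhept-5-en-2-yl]-5-methylcyclohexyl (2Z)-2-methylbut-2-enoate | C/C=C(/C)C(=O)O[C@@H]1C[C@H](C)[C@H](OC(C)=O)C[C@H]1[C@H](C)C[C@H](C=C(C)C)OC(C)=O | target

**Step count and risks**

Total step count: 11. Longest linear sequence: 11 steps (1 → 20); compounds 2, 10 and 12 enter as single-step inputs.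

Steps most likely to fail:

Step 6. The catalytic enamine of 12 may add too slowly to the β-branched, unactivated enone, so that self-aldol condensation of the aldehyde and catalyst deactivation outrun the cross-Michael addition; the catalyst may also fail to override the facial bias of the side-chain stereocentre. The fallback is a stoichiometric Stork enamine annulation by way of a hetero-Diels–Alder adduct; it sets out from 11 and 12 and comes back to the route at 15. Compound 12 is condensed with pyrrolidine (K2CO3, Et2O, 0 °C) to the enamine 1-[(E)-2-(tert-butyldimethylsilyloxy)ethenyl]pyrrolidine F1, which is far more nucleophilic than a catalytic enamine. Heating F1 with 11 (MeCN, 60 °C) should give the inverse-electron-demand [4+2] adduct, the 2-pyrrolidinyl-3,4-dihydro-2H-pyran (4R,6R)-6-[(3S,4R)-3-(tert-butyldimethylsilyloxy)-6-ethyl-2-(pyrrolidin-1-yl)-3,4-dihydro-2H-pyran-4-yl]-2-methylhept-2-en-4-yl acetate F2 (endo mode, silyloxy group trans to the side chain). Buffered hydrolysis (AcOH, NaOAc, H2O, THF) releases keto aldehyde 13, which is closed with piperidinium acetate to 15. Facial selectivity then rests on the substrate, and a ring diastereomer would have to be removed by chromatography at 15.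

Step 11. Acylation of the hindered equatorial alcohol may be slow enough that the angeloyl group isomerises to the tiglate under the warm, basic conditions. The fallback builds the (Z)-double bond on the ester instead of transferring it; it sets out from 19 and comes back at 20. Compound 19 is esterified with 2-[bis(2,2,2-trifluoroethoxy)phosphoryl]propanoic acid (DCC, DMAP, CH2Cl2) to the phosphonate ester (1R,2S,4R,5S)-4-acetoxy-2-[(2R,4R)-4-acetoxy-6-methylhept-5-en-2-yl]-5-methylcyclohexyl 2-[bis(2,2,2-trifluoroethoxy)phosphoryl]propanoate F3. Still–Gennari olefination of F3 with acetaldehyde (KN(SiMe3)2, 18-crown-6, THF, −78 °C) should give the (Z)-2-methylbut-2-enoate 20 directly.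

Step 4. Reduction of the amide may be accompanied by attack on the allylic acetate, and the α-branched aldehyde may epimerise before or during the olefination. The fallback avoids both the amide and the free aldehyde; it sets out from 6 and comes back at 11. i-Bu2AlH (toluene, −78 °C) reduces 6 to the lactol (3R,5R)-3-methyl-5-(2-methylprop-1-en-1-yl)oxolan-2-ol F4. Wittig olefination of its open hydroxy aldehyde form with 1-(triphenylphosphoranylidene)butan-2-one (toluene, 60 °C) gives the hydroxy enone (4E,6R,8R)-8-hydroxy-6,10-dimethylundeca-4,9-dien-3-one F5, which is acetylated at once (Ac2O, pyridine, DMAP) to 11 before oxa-Michael closure can set in.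

**Further compounds**

F1 | step 6 | 1-[(E)-2-(tert-butyldimethylsilyloxy)ethenyl]pyrrolidine | CC(C)(C)[Si](C)(C)O/C=C/N1CCCC1
F2 | step 6 | (4R,6R)-6-[(3S,4R)-3-(tert-butyldimethylsilyloxy)-6-ethyl-2-(pyrrolidin-1-yl)-3,4-dihydro-2H-pyran-4-yl]-2-methylhept-2-en-4-yl acetate | CCC1=C[C@@H]([C@H](C)C[C@H](C=C(C)C)OC(C)=O)[C@H](O[Si](C)(C)C(C)(C)C)C(N2CCCC2)O1
F3 | step 11 | (1R,2S,4R,5S)-4-acetoxy-2-[(2R,4R)-4-acetoxy-6-methylhept-5-en-2-yl]-5-methylcyclohexyl 2-[bis(2,2,2-trifluoroethoxy)phosphoryl]propanoate | CC(C(=O)O[C@@H]1C[C@H](C)[C@H](OC(C)=O)C[C@H]1[C@H](C)C[C@H](C=C(C)C)OC(C)=O)P(=O)(OCC(F)(F)F)OCC(F)(F)F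
F4 | step 4 | (3R,5R)-3-methyl-5-(2-methylprop-1-en-1-yl)oxolan-2-ol | C[C@@H]1C[C@H](C=C(C)C)OC1O
F5 | step 4 | (4E,6R,8R)-8-hydroxy-6,10-dimethylundeca-4,9-dien-3-one | CCC(=O)/C=C/[C@H](C)C[C@@H](O)C=C(C)C
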